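**Retrosynthetic overview**
- The target is reached by one global fluoride desilylation of a tris-silyl-protected (2S)-flavanone.
- Ring C is the only ring formed, and it is formed last: an enantioselective intramolecular oxa-Michael addition of a 2-hydroxyaryl alkylidene β-ketoester sets C2, then the activating tert-butyl ester is removed by decarboxylation.
- The alkylidene β-ketoester comes from a Knoevenagel-type aldol condensation (C2–C3 bond) of the ring A β-ketoester with silyl-protected 3,4-dihydroxybenzaldehyde (ring B).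
- The β-ketoester comes from a crossed Claisen condensation (C3–C4 bond) of a methyl salicylate with the enolate of tert-butyl acetate.
- The salicylate carries the (E)-hydroxyprenyl chain, built from a 3-allyl group (aromatic Claisen rearrangement, cross-metathesis with methacrolein, reduction); rings A and B are bought.

The thiourea is used as the pseudoenantiomer that gives the (2S) series in the oxa-Michael step; CD and chiral HPLC on the first run confirm the sense of induction.

**Route**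

Step 1
Reactants: 1 methyl 2-hydroxy-4-methoxybenzoate
Product: 2 methyl 4-methoxy-2-(prop-2-en-1-yloxy)benzoate
Conditions: allyl bromide (1.5 equiv), K2CO3 (2 equiv), DMF, 60 °C
Reagents that add atoms: allyl bromide C=CCBr
Why: Williamson ether synthesis, in which K2CO3 in warm DMF breaks the ester-chelated hydrogen bond and the phenoxide displaces bromide by SN2.

Step 2
Reactants: 2 methyl 4-methoxy-2-(prop-2-en-1-yloxy)benzoate
Product: 4 methyl 2-hydroxy-4-methoxy-3-(prop-2-en-1-yl)benzoate, via ortho-dienone 3 (not isolated)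
Conditions: N,N-diethylaniline, 200 °C
Reagents that add atoms: none
Why: Aromatic Claisen rearrangement, in which the [3,3] shift can only end productively at C3 (the one free ortho position) and dienone 3 tautomerises at once to the phenol, fixing the 1,2,3,4-pattern of ring A.

Step 3
Reactants: 4 methyl 2-hydroxy-4-methoxy-3-(prop-2-en-1-yl)benzoate
Product: 5 methyl 2-hydroxy-4-methoxy-3-[(2E)-3-methyl-4-oxobut-2-en-1-yl]benzoate
Conditions: methacrolein (5 equiv), second-generation Hoveyda–Grubbs catalyst RuCl2(H2IMes)(=CH-C6H4-2-OiPr) (5 mol%), 1,4-benzoquinone (10 mol%), CH2Cl2, 40 °C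
Reagents that add atoms: methacrolein CC(=C)C=O
Why: Olefin cross-metathesis of a terminal alkene with a 1,1-disubstituted enal gives the trisubstituted enal under thermodynamic control as the E isomer (formyl trans to the benzylic chain), with benzoquinone suppressing ruthenium hydride migration of the allyl double bond.

Step 4
Reactants: 5 methyl 2-hydroxy-4-methoxy-3-[(2E)-3-methyl-4-oxobut-2-en-1-yl]benzoate
Product: 6 methyl 2-hydroxy-3-[(2E)-4-hydroxy-3-methylbut-2-en-1-yl]-4-methoxybenzoate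
Conditions: NaBH4, CeCl3·7H2O, MeOH, 0 °C
Reagents that add atoms: none
Why: Luche reduction, in which the cerium-activated aldehyde is reduced 1,2 within minutes under nearly neutral conditions, leaving the aryl ester and the alkene geometry untouched and giving the phenol no time to add to the enal.

Step 5
Reactants: 6 methyl 2-hydroxy-3-[(2E)-4-hydroxy-3-methylbut-2-en-1-yl]-4-methoxybenzoate
Product: 7 methyl 3-[(2E)-4-[(tert-butyldiphenylsilyl)oxy]-3-methylbut-2-en-1-yl]-2-hydroxy-4-methoxybenzoate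
Conditions: TBDPSCl (1.05 equiv), imidazole, CH2Cl2, 0 °C
Reagents that add atoms: TBDPSCl CC(C)(C)[Si](Cl)(c1ccccc1)c1ccccc1
Why: Silyl ether formation is selective for the unhindered primary allylic alcohol because the phenol is flanked on both sides and hydrogen-bonded to the ester carbonyl.

Step 6
Reactants: 7 methyl 3-[(2E)-4-[(tert-butyldiphenylsilyl)oxy]-3-methylbut-2-en-1-yl]-2-hydroxy-4-methoxybenzoate
Product: 8 tert-butyl 3-{3-[(2E)-4-[(tert-butyldiphenylsilyl)oxy]-3-methylbut-2-en-1-yl]-2-hydroxy-4-methoxyphenyl}-3-oxopropanoate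
Conditions: tert-butyl acetate (4.1 equiv), LiN(iPr)2 (LDA, 4.0 equiv), THF, −78 °C; then 7, −78 to 0 °C; aqueous NH4Cl
Reagents that add atoms: tert-butyl acetate CC(=O)OC(C)(C)C
Why: Crossed Claisen condensation, in which the preformed ester enolate adds to the methyl ester and the product is protected from a second addition as its phenoxide/β-ketoester dianion until the quench.

Step 7
Reactants: 9 3,4-dihydroxybenzaldehyde
Product: 10 3,4-bis(tert-butyldimethylsilyloxy)benzaldehyde
Conditions: TBSCl (2.4 equiv), imidazole (5 equiv), DMF, rt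
Reagents that add atoms: TBSCl CC(C)(C)[Si](C)(C)Cl
Why: Standard silylation of both phenols gives an aldehyde whose protecting groups tolerate the amine and acid steps ahead and come off with fluoride at the end together with the side-chain silyl ether.

Step 8
Reactants: 8 tert-butyl 3-{3-[(2E)-4-[(tert-butyldiphenylsilyl)oxy]-3-methylbut-2-en-1-yl]-2-hydroxy-4-methoxyphenyl}-3-oxopropanoate; 10 3,4-bis(tert-butyldimethylsilyloxy)benzaldehyde
Product: 11 tert-butyl 2-{3-[(2E)-4-[(tert-butyldiphenylsilyl)oxy]-3-methylbut-2-en-1-yl]-2-hydroxy-4-methoxybenzoyl}-3-[3,4-bis(tert-butyldimethylsilyloxy)phenyl]prop-2-enoate (E/Z mixture at the new double bond)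
Conditions: piperidine (0.2 equiv), AcOH (0.2 equiv), 4 Å molecular sieves, toluene, rt to 40 °C; prompt chromatography
Reagents that add atoms: none
Why: Knoevenagel-type aldol condensation, in which the active methylene of 8 adds to the piperidinium iminium of 10 and eliminates amine and water, joining the ring A and ring B fragments through the future C2–C3 bond while the buffered catalyst keeps the free phenol from closing prematurely.

Step 9
Reactants: 11 tert-butyl 2-{3-[(2E)-4-[(tert-butyldiphenylsilyl)oxy]-3-methylbut-2-en-1-yl]-2-hydroxy-4-methoxybenzoyl}-3-[3,4-bis(tert-butyldimethylsilyloxy)phenyl]prop-2-enoate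
Product: 14 (2S)-2-[3,4-bis(tert-butyldimethylsilyloxy)phenyl]-8-[(2E)-4-[(tert-butyldiphenylsilyl)oxy]-3-methylbut-2-en-1-yl]-7-methoxy-2,3-dihydro-4H-chromen-4-one, via tert-butyl ester 12 (not isolated), via beta-keto acid 13 (not isolated)
Conditions: 1-[3,5-bis(trifluoromethyl)phenyl]-3-(6'-methoxycinchonan-9-yl)thiourea (9-epi, quinidine- or quinine-derived, 10 mol%, pseudoenantiomer chosen for 2S), toluene, −25 °C; then TsOH (0.5 equiv), 80 °C
Reagents that add atoms: none
Why: Organocatalytic enantioselective intramolecular oxa-Michael addition closes ring C, the thiourea binding the β-ketoester while the quinuclidine nitrogen delivers the phenol to one face of the alkylidene to set C2 as S, and acid-mediated loss of isobutylene followed by decarboxylation then removes the activating ester in the same pot before C2 can equilibrate.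

Step 10
Reactants: 14 (2S)-2-[3,4-bis(tert-butyldimethylsilyloxy)phenyl]-8-[(2E)-4-[(tert-butyldiphenylsilyl)oxy]-3-methylbut-2-en-1-yl]-7-methoxy-2,3-dihydro-4H-chromen-4-one
Product: 15 (2S)-2-(3,4-dihydroxyphenyl)-8-[(2E)-4-hydroxy-3-methylbut-2-en-1-yl]-7-methoxy-2,3-dihydro-4H-chromen-4-one
Conditions: Bu4NF (4 equiv), AcOH (4 equiv), THF, 0 °C to rt; pH 5 work-up; recrystallisation
Reagents that add atoms: none
Why: Fluoride-mediated desilylation buffered to slight acidity removes all three silyl ethers in one operation without forming the phenoxide or enolate that would open the flavanone by retro-oxa-Michael reaction and erode the C2 configuration.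

Enantiopurity: step 9 is expected to give roughly 80–94% ee. It is raised to a single enantiomer by recrystallisation of 15, or by preparative chiral HPLC of 14. The CD spectrum of 15 confirms the 2S configuration.

**Compound list**
1 | methyl 2-hydroxy-4-methoxybenzoate | COC(=O)c1ccc(OC)cc1O | starting material
2 | methyl 4-methoxy-2-(prop-2-en-1-yloxy)benzoate | COC(=O)c1ccc(OC)cc1OCC=C | intermediate
3 | methyl 4-methoxy-6-oxo-5-(prop-2-en-1-yl)cyclohexa-1,3-diene-1-carboxylate (ortho-dienone, racemic) | COC(=O)C1=CC=C(OC)C(CC=C)C1=O | intermediate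
4 | methyl 2-hydroxy-4-methoxy-3-(prop-2-en-1-yl)benzoate | COC(=O)c1ccc(OC)c(CC=C)c1O | intermediate
5 | methyl 2-hydroxy-4-methoxy-3-[(2E)-3-methyl-4-oxobut-2-en-1-yl]benzoate | COC(=O)c1ccc(OC)c(C/C=C(\C)C=O)c1O | intermediate
6 | methyl 2-hydroxy-3-[(2E)-4-hydroxy-3-methylbut-2-en-1-yl]-4-methoxybenzoate | COC(=O)c1ccc(OC)c(C/C=C(\C)CO)c1O | intermediate
7 | methyl 3-[(2E)-4-[(tert-butyldiphenylsilyl)oxy]-3-methylbut-2-en-1-yl]-2-hydroxy-4-methoxybenzoate | COC(=O)c1ccc(OC)c(C/C=C(\C)CO[Si](c2ccccc2)(c2ccccc2)C(C)(C)C)c1O | intermediate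
8 | tert-butyl 3-{3-[(2E)-4-[(tert-butyldiphenylsilyl)oxy]-3-methylbut-2-en-1-yl]-2-hydroxy-4-methoxyphenyl}-3-oxopropanoate | CC(C)(C)OC(=O)CC(=O)c1ccc(OC)c(C/C=C(\C)CO[Si](c2ccccc2)(c2ccccc2)C(C)(C)C)c1O | intermediate
9 | 3,4-dihydroxybenzaldehyde | O=Cc1ccc(O)c(O)c1 | starting material
10 | 3,4-bis(tert-butyldimethylsilyloxy)benzaldehyde | O=Cc1ccc(O[Si](C)(C)C(C)(C)C)c(O[Si](C)(C)C(C)(C)C)c1 | intermediate
11 | tert-butyl 2-{3-[(2E)-4-[(tert-butyldiphenylsilyl)oxy]-3-methylbut-2-en-1-yl]-2-hydroxy-4-methoxybenzoyl}-3-[3,4-bis(tert-butyldimethylsilyloxy)phenyl]prop-2-enoate (E/Z mixture at the new double bond) | CC(C)(C)OC(=O)C(=Cc1ccc(O[Si](C)(C)C(C)(C)C)c(O[Si](C)(C)C(C)(C)C)c1)C(=O)c1ccc(OC)c(C/C=C(\C)CO[Si](c2ccccc2)(c2ccccc2)C(C)(C)C)c1O | intermediate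
12 | tert-butyl (2S)-2-[3,4-bis(tert-butyldimethylsilyloxy)phenyl]-8-[(2E)-4-[(tert-butyldiphenylsilyl)oxy]-3-methylbut-2-en-1-yl]-7-methoxy-4-oxo-3,4-dihydro-2H-chromene-3-carboxylate (C3 epimers/enol) | COc1ccc2c(c1C/C=C(\C)CO[Si](c1ccccc1)(c1ccccc1)C(C)(C)C)O[C@H](c1ccc(O[Si](C)(C)C(C)(C)C)c(O[Si](C)(C)C(C)(C)C)c1)C(C(=O)OC(C)(C)C)C2=O | intermediate
13 | (2S)-2-[3,4-bis(tert-butyldimethylsilyloxy)phenyl]-8-[(2E)-4-[(tert-butyldiphenylsilyl)oxy]-3-methylbut-2-en-1-yl]-7-methoxy-4-oxo-3,4-dihydro-2H-chromene-3-carboxylic acid (C3 epimers) | COc1ccc2c(c1C/C=C(\C)CO[Si](c1ccccc1)(c1ccccc1)C(C)(C)C)O[C@H](c1ccc(O[Si](C)(C)C(C)(C)C)c(O[Si](C)(C)C(C)(C)C)c1)C(C(=O)O)C2=O | intermediate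
14 | (2S)-2-[3,4-bis(tert-butyldimethylsilyloxy)phenyl]-8-[(2E)-4-[(tert-butyldiphenylsilyl)oxy]-3-methylbut-2-en-1-yl]-7-methoxy-2,3-dihydro-4H-chromen-4-one | COc1ccc2c(c1C/C=C(\C)CO[Si](c1ccccc1)(c1ccccc1)C(C)(C)C)O[C@H](c1ccc(O[Si](C)(C)C(C)(C)C)c(O[Si](C)(C)C(C)(C)C)c1)CC2=O | intermediate
15 | (2S)-2-(3,4-dihydroxyphenyl)-8-[(2E)-4-hydroxy-3-methylbut-2-en-1-yl]-7-methoxy-2,3-dihydro-4H-chromen-4-one | COc1ccc2c(c1C/C=C(\C)CO)O[C@H](c1ccc(O)c(O)c1)CC2=O | target

**Totals**
Total step count: 10. Longest linear sequence: 9 steps (steps 1 to 6, then 8, 9 and 10); step 7 is a one-step side branch.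

**Steps most likely to fail, with fallbacks**

Step 9 (enantioselective ring closure and decarboxylation). The 8-substituent sits next to the reacting phenol and may lower the selectivity, and the silyl ethers must survive TsOH at 80 °C. The fallback replaces asymmetric catalysis by a kinetic resolution; it sets out from 11 and comes back at 14.
- Compound 11 is cyclised with an achiral base (DABCO 10 mol%, toluene, rt) to racemic tert-butyl 2-[3,4-bis(tert-butyldimethylsilyloxy)phenyl]-8-[(2E)-4-[(tert-butyldiphenylsilyl)oxy]-3-methylbut-2-en-1-yl]-7-methoxy-4-oxo-3,4-dihydro-2H-chromene-3-carboxylate F8.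
- TsOH at 80 °C takes this through the racemic 3-carboxylic acid F9 to the racemic flavanone F10.
- Asymmetric transfer hydrogenation (RhCl(Cp*)[(R,R)-TsDPEN] 1 mol%, HCO2H/Et3N 5:2, EtOAc, rt, stopped near 55% conversion) is expected to reduce only the 2R ketone, giving the cis alcohol (2R,4R)-2-[3,4-bis(tert-butyldimethylsilyloxy)phenyl]-8-[(2E)-4-[(tert-butyldiphenylsilyl)oxy]-3-methylbut-2-en-1-yl]-7-methoxy-3,4-dihydro-2H-chromen-4-ol F11.
- F11 is removed on silica and the untouched 2S ketone is 14 (at most 50% from racemate). The same resolution polishes under-enriched 14 from the main step.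

Step 6 (crossed Claisen condensation). The ester carbonyl is deactivated by the ortho phenoxide and the para methoxy group and may not accept the enolate. The fallback is a decarboxylative acylation of a malonate half-ester; it sets out from 7 and comes back at 8.
- Saponification (LiOH, THF/MeOH/H2O, 50 °C) gives 3-[(2E)-4-[(tert-butyldiphenylsilyl)oxy]-3-methylbut-2-en-1-yl]-2-hydroxy-4-methoxybenzoic acid F5.
- CDI (1,1'-carbonyldiimidazole, 1.05 equiv, THF, rt) gives the acyl imidazolide F6.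
- Mg(O2CCH2CO2tBu)2 (THF, 40 °C) gives the tert-butyl hydrogen aroylmalonate F7 as its magnesium chelate, which loses CO2 on work-up at pH 4 to give 8.

Step 3 (cross-metathesis). Methacrolein is a reluctant partner and the ortho-allylphenol can isomerise to the propenyl arene. The fallback builds the enal by olefination instead; it sets out from 4 and comes back at 6.
- Ac2O/pyridine gives methyl 2-acetoxy-4-methoxy-3-(prop-2-en-1-yl)benzoate F1.
- Lemieux–Johnson cleavage (OsO4 cat., NaIO4, 2,6-lutidine, dioxane/water) gives methyl 2-acetoxy-4-methoxy-3-(2-oxoethyl)benzoate F2.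
- Wittig reaction with the stabilised ylide Ph3P=C(CH3)CHO (toluene, 80 °C) gives methyl 2-acetoxy-4-methoxy-3-[(2E)-3-methyl-4-oxobut-2-en-1-yl]benzoate F3 with high E selectivity.
- NaBH4/CeCl3·7H2O (MeOH, 0 °C) gives methyl 2-acetoxy-3-[(2E)-4-hydroxy-3-methylbut-2-en-1-yl]-4-methoxybenzoate F4, and K2CO3 in MeOH at rt removes the aryl acetate to give 6.

**Further compounds**
F1 | step 3 | methyl 2-acetoxy-4-methoxy-3-(prop-2-en-1-yl)benzoate | COC(=O)c1ccc(OC)c(CC=C)c1OC(C)=O
F2 | step 3 | methyl 2-acetoxy-4-methoxy-3-(2-oxoethyl)benzoate | COC(=O)c1ccc(OC)c(CC=O)c1OC(C)=O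
F3 | step 3 | methyl 2-acetoxy-4-methoxy-3-[(2E)-3-methyl-4-oxobut-2-en-1-yl]benzoate | COC(=O)c1ccc(OC)c(C/C=C(\C)C=O)c1OC(C)=O
F4 | step 3 | methyl 2-acetoxy-3-[(2E)-4-hydroxy-3-methylbut-2-en-1-yl]-4-methoxybenzoate | COC(=O)c1ccc(OC)c(C/C=C(\C)CO)c1OC(C)=O
F5 | step 6 | 3-[(2E)-4-[(tert-butyldiphenylsilyl)oxy]-3-methylbut-2-en-1-yl]-2-hydroxy-4-methoxybenzoic acid | OC(=O)c1ccc(OC)c(C/C=C(\C)CO[Si](c2ccccc2)(c2ccccc2)C(C)(C)C)c1O
F6 | step 6 | {3-[(2E)-4-[(tert-butyldiphenylsilyl)oxy]-3-methylbut-2-en-1-yl]-2-hydroxy-4-methoxyphenyl}(1H-imidazol-1-yl)methanone | O=C(n1ccnc1)c1ccc(OC)c(C/C=C(\C)CO[Si](c2ccccc2)(c2ccccc2)C(C)(C)C)c1O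
F7 | step 6 | 3-tert-butoxy-2-{3-[(2E)-4-[(tert-butyldiphenylsilyl)oxy]-3-methylbut-2-en-1-yl]-2-hydroxy-4-methoxybenzoyl}-3-oxopropanoic acid | OC(=O)C(C(=O)OC(C)(C)C)C(=O)c1ccc(OC)c(C/C=C(\C)CO[Si](c2ccccc2)(c2ccccc2)C(C)(C)C)c1O
F8 | step 9 | racemic tert-butyl 2-[3,4-bis(tert-butyldimethylsilyloxy)phenyl]-8-[(2E)-4-[(tert-butyldiphenylsilyl)oxy]-3-methylbut-2-en-1-yl]-7-methoxy-4-oxo-3,4-dihydro-2H-chromene-3-carboxylate | COc1ccc2c(c1C/C=C(\C)CO[Si](c1ccccc1)(c1ccccc1)C(C)(C)C)OC(c1ccc(O[Si](C)(C)C(C)(C)C)c(O[Si](C)(C)C(C)(C)C)c1)C(C(=O)OC(C)(C)C)C2=O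
F9 | step 9 | racemic 2-[3,4-bis(tert-butyldimethylsilyloxy)phenyl]-8-[(2E)-4-[(tert-butyldiphenylsilyl)oxy]-3-methylbut-2-en-1-yl]-7-methoxy-4-oxo-3,4-dihydro-2H-chromene-3-carboxylic acid | COc1ccc2c(c1C/C=C(\C)CO[Si](c1ccccc1)(c1ccccc1)C(C)(C)C)OC(c1ccc(O[Si](C)(C)C(C)(C)C)c(O[Si](C)(C)C(C)(C)C)c1)C(C(=O)O)C2=O
F10 | step 9 | racemic 2-[3,4-bis(tert-butyldimethylsilyloxy)phenyl]-8-[(2E)-4-[(tert-butyldiphenylsilyl)oxy]-3-methylbut-2-en-1-yl]-7-methoxy-2,3-dihydro-4H-chromen-4-one | COc1ccc2c(c1C/C=C(\C)CO[Si](c1ccccc1)(c1ccccc1)C(C)(C)C)OC(c1ccc(O[Si](C)(C)C(C)(C)C)c(O[Si](C)(C)C(C)(C)C)c1)CC2=O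
F11 | step 9 | (2R,4R)-2-[3,4-bis(tert-butyldimethylsilyloxy)phenyl]-8-[(2E)-4-[(tert-butyldiphenylsilyl)oxy]-3-methylbut-2-en-1-yl]-7-methoxy-3,4-dihydro-2H-chromen-4-ol | COc1ccc2c(c1C/C=C(\C)CO[Si](c1ccccc1)(c1ccccc1)C(C)(C)C)O[C@@H](c1ccc(O[Si](C)(C)C(C)(C)C)c(O[Si](C)(C)C(C)(C)C)c1)C[C@H]2O
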